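The amber run is this very flask followed so far: its target climbs fast, then lies flat from 40.0 min to 180 min, at a mean of 44.7%.

| flask | starting material | partner | second substrate | remark | time |
|---|---|---|---|---|---|
| amber | 0.20 M | 0.20 M | 0.40 M | the very flask that is asked about, followed so far |  |
| flask | 0.20 M | 0.200 M | 0.400 M |  | 5.0 h |

- amber (time / min: target / %): 15.0: 36.7; 25.0: 41.0; 40.0: 45.0; 60.0: 44.7; 120: 44.5; 180: 44.6

(readings scatter by 0.5 percentage points)

- south-west: at 5.0 h add partner, 50.0% of the amount charged, then wait 10 h
- south-east: change nothing and wait 10 h more
- west: at 5.0 h take out 90% of the target then present, then wait 10 h
- north: at 5.0 h add starting material, 50.0% of the amount charged, then wait 10 h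

- removed target is counted in
- additions bring no volume worth counting

- target, in percent of the starting material first charged, at 5.0 h
- which option adds most target ("none" when 2 percentage points or less is all one gets) (south-west / south-east / west / north / none)
- target present, with what was taken out counted in, in percent of the starting material first charged, after south-west
- target present, with what was taken out counted in, in percent of the starting material first charged, after south-east

Keep a ledger of the 0.20 M of partner, taking one partner per target. The first entry is the target on amber's plateau, 0.0894 M. The second is free partner, 0.111 M, with free starting material at 0.111 M. An exhausted partner would need that whole second entry booked to the second substrate, and no reading shows such an entry, so I book it as nil and read the stop as a balance. That is my reckoning, and amber can't prove it.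

Now follow one molecule of starting material, which flips between free and bound. Amber's entries give 7.31 M⁻¹ for [target]/([starting material][partner]), the plateau quotient, which is the equilibrium constant if the balance holds. The molecule's odds of being target are this quotient times [partner].

Closing the books with it, south-east adds nothing and 5.0 h stays at 44.7%. South-west comes to 57.5%, and north to the same sum, the charges being equal. West takes out 0.0805 M of target, which leaves 0.120 M each of starting material and partner, free and bound together, and that flask refills to 61.7%, counting what was taken out, which is more than south-west. So I name west.

The forecast differs: 44.6% now, south-west best, 64% after south-west, 44.6% after south-east, on the ground that “The stop looks abrupt rather than a smooth relaxation, which favours exhaustion”.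

The flask gives 44.8% at 5.0 h. Most is added by west, 17 percentage points against 13 points for south-west, 13 points for north and 0 points for south-east. South-west reaches 57.6% and south-east 44.8%.

    starting material + partner ⇌ target (K = 7.84 M⁻¹, k = 0.311 M⁻¹ min⁻¹)
    second substrate + partner ⇌ second product (K = 0.176 M⁻¹, k = 0.0512 M⁻¹ min⁻¹)

The flask stops with 51.7% of its partner free at 300 min. The main reason is the backward run from target to starting material and partner: the simulated run without it holds 94.6% at 5.0 h against 44.8%. Carried on, 7.31 M⁻¹ gave west 61.7%, and the flask holds 61.7%. For the neighbour flask charged with 0.50 M of partner, the same quotient gives 72.2% of target, and that flask holds 72.3%.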